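The runs are calculated with made-up constants; noise was put on by code.

A small charge of catalyst, 0.20 mM, works on substrate and reagent, and Ruth and Karl disagree about what happens after the target stops rising.

| flask | substrate | reagent | catalyst | remark | time |
|---|---|---|---|---|---|
| alpha | 0.010 M | 5 mM | 0.20 mM | run made earlier |  |
| epsilon | 0.010 M | 7.5 mM | 0.20 mM | run made earlier |  |
| gamma | 0.015 M | 10 mM | 0.20 mM | run made earlier |  |
| Wednesday's | 0.010 M | 10.0 mM | 0.20 mM |  | 1.0 h |
| Friday's | 0.010 M | 10.0 mM | 0.20 mM |  | 2.0 h |
| Tuesday's | 0.010 M | 10.0 mM | 0.20 mM |  | 4.0 h |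

| run | time / min | target / % | substrate / % |
|---|---|---|---|
| alpha | 2.50 | 14.3 | 86.3 |
| alpha | 8.00 | 26.4 | 72.6 |
| alpha | 12.0 | 29.6 | 68.5 |
| alpha | 20.0 | 32.7 | 63.5 |
| alpha | 30.0 | 32.3 | 61.4 |
| alpha | 40.0 | 31.8 | 62.2 |
| epsilon | 3.00 | 22.0 | 78.1 |
| epsilon | 5.00 | 30.4 | 67.5 |
| epsilon | 8.00 | 39.2 | 59.9 |
| epsilon | 12.0 | 42.8 | 54.6 |
| epsilon | 20.0 | 48.7 | 47.7 |
| epsilon | 40.0 | 47.3 | 42.0 |
| gamma | 3.00 | 23.2 | 76.2 |
| gamma | 10.0 | 42.8 | 56.4 |
| gamma | 15.0 | 47.0 | 53.8 |
| gamma | 25.0 | 46.5 | 46.5 |
| gamma | 40.0 | 45.0 | 47.5 |

(scatter of a reading: 1 percentage point)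

* which of the two there is more of at the end, Wednesday's (over-reaction product / target)
* which of the two there is more of at the end, Friday's (over-reaction product / target)
* which of the two there is more of at the end, Tuesday's (over-reaction product / target)
* how much target is there at the end, in percent of the substrate charged: Wednesday's
* how much target is there at the end, in percent of the substrate charged: Friday's
* how much target is there at the end, in percent of the substrate charged: Tuesday's



Ruth says the flask stalls. In epsilon the target goes from 48.7% at 20.0 min to 47.3% at 40.0 min, a drop of 1.4 percentage points against a scatter of 1 point, so in her view waiting costs little.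

Karl answers that flat is not still. In epsilon substrate and target together fall short of the charge, and the gap widens from 3.6 points to 11 points over that same window. He reads the gap as over-reaction product and supposes d[over-reaction product]/dt = k[target]. Integrated, this says that the gap equals k times the area under the target curve, which trapezoids give from the readings. Gap over area at the last reading is 0.00528 min⁻¹ in alpha, 0.00637 min⁻¹ in epsilon and 0.00456 min⁻¹ in gamma. Their mean, read with the scatter of the gaps, is the leak constant, the pseudo-first-order rate at which target turns into over-reaction product at this catalyst charge: 0.00540 min⁻¹. That is a half-life of 2.14 h, longer than Ruth's window of 20.0 min, and in that window epsilon's substrate reading still falls from 47.7% to 42.0%, so a flat target there can hide the loss.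

I take Karl's side and reckon on. Substrate gone per reagent charged is 75.6% in alpha, 77.3% in epsilon and 78.7% in gamma at the last readings, with substrate still standing, so reagent looks like the limiting reagent. The mean share, 77.2%, gives a total turned over of X = 77.2% for the new flasks. Counting the making as done at 12.0 min, a crude clock start s taken from epsilon, [target] = X exp(−k(t − s)). I commit to 59.6% on Wednesday's, 43.1% on Friday's and 22.5% on Tuesday's. In this reckoning target falls to half of X at 2.34 h, where the over-reaction product draws level with it, so I put target ahead on Friday's and behind on Tuesday's.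

The forecast, reading the flask as Ruth does, gives 53%, 51.5% and 49%, with target ahead on Tuesday's, since “extra time should add little”.

Wednesday's ends at 57.0% target, Friday's at 45.2% and Tuesday's at 28.1%, with 58.1% of over-reaction product on Tuesday's.

    substrate + reagent + catalyst → target + catalyst, rate k1*[substrate]*[reagent]*[catalyst]/(1 + ([substrate]/sat1)) (9.70 mM, k = 1.40 × 10⁵ M⁻² min⁻¹)
    catalyst + target → catalyst + over-reaction product (k = 27.0 M⁻¹ min⁻¹)
    reagent ⇌ dormant form (K = 6.20, k = 0.0410 min⁻¹)

Ruth's picture stands for the window she read in epsilon, Karl's for the hours after it. At Tuesday's end target is made more slowly than it is used up, at 0.258 of that rate. Take a neighbour of Tuesday's flask with 0.0025 M of reagent: X is 19.3%, and the leak constant leaves 5.63% as target. That flask holds 7.43% of target and 15.6% of over-reaction product.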